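The meeting began at the late end of the run: the chair asked by which exits target leaves the reaction phase of this flask once starting material has been bound, and how those exits divide it. Reagent crosses from the second phase into the reaction phase and binds starting material reversibly to give target, which then passes into the second phase as product, decays to decomposed product or over-reaction product, or turns reversibly into its isomer. The flask and the questions were tabled as follows.

starting material 1.2 M; reagent in the second phase 2.40 M; time 15 min; volume of the second phase over the first 1.0

* target and product in the second phase together at 15 min, in percent of the starting material charged
* the change that raises the amount of target and product in the second phase together at 15 min, in percent of the starting material charged most ("none" if none brings more than 2 percentage points) (larch / cedar / alder / none)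
* amount of target and product in the second phase together at 15 min, in percent of the starting material charged, after cedar

- amounts and yields of target count product in the second phase too
- in the second phase: reagent in the second phase, product in the second phase; everything else is in the first
- charges count per volume of the first phase; a concentration in a rate is the amount of a species over the volume of its own phase; every rate counts per litre of the first phase
- run time (flask): 15 min

    reagent in the reaction phase ⇌ reagent in the second phase, rate k1*([reagent in the reaction phase] - [reagent in the second phase]/K1) per volume of the first phase (K1 = 0.533, k1 = 0.0121 s⁻¹)
    starting material + reagent in the reaction phase ⇌ target (K2 = 0.81 M⁻¹, k2 = 0.0104 M⁻¹ s⁻¹)
    target ⇌ product in the second phase, rate k3*([target] - [product in the second phase]/K3) per volume of the first phase (K3 = 24.8, k3 = 0.00282 s⁻¹)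
    target → decomposed product (k4 = 0.00141 s⁻¹)
    target → over-reaction product (k5 = 0.00161 s⁻¹)
    target ⇌ isomer of the product (K6 = 0.85, k6 = 0.00183 s⁻¹)

Taking the minutes, I argued by hand that the concentration carrying the order of these rates is that of target in the reaction phase, since the uptake, with coefficient 0.00282 s⁻¹, and the two losses, with constants 0.00141 s⁻¹ and 0.00161 s⁻¹, are each first order in it, so that it cancels from their ratio. Setting aside the return from the second phase, whose partition ratio is 24.8, I called the uptake coefficient divided by itself plus the two loss constants the extraction share, a selectivity factor, and it comes to 48.3%. By these exits target drains with a half-life of 1.98 min, shorter than the run of 15 min, so I committed to about 48.3% for the yield, an estimate that leaves the isomer and any unbound starting material out of the count. Neither reagent change enters the share, whereas doubling the uptake coefficient, which is cedar, lifts it to 65.1%, a gain of 17 percentage points.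

The forecast, brought by a colleague, put the yield at 43%, lower than my figure, named cedar as the best change and gave 59% after it, also lower than mine, holding that “Extraction is therefore the selectivity-setting step”.

The simulation gives a yield of 41.2%, names cedar as the best change, and reaches 55.4% after it; the gains are 0.066 points for larch, 14 points for cedar and 2.6 points for alder.

The main reason for this flask's yield is the pace of the uptake: the run with that limit on its pace taken away stands at 84.2% against 41.2%. At 15.0 min this flask's product in the second phase, over itself plus decomposed and over-reaction product, reads 46.7% against the extraction share of 48.3%. The neighbour flask charged with 3.0 M of starting material, which reaches a yield of 31.6% with 31.2% of that starting material still unbound, reads 46.7%.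

(The numbers of this flask come from no measurement.)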